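## Analysis of the target

Target 18 is a flavanone. Ring A is the benzene ring C4a–C8a, ring C is the pyranone O1/C2/C3/C4, and ring B is the 4-hydroxyphenyl group on C2. It carries OMe at C5, OH at C7 and, at C8, the methine C3'' of a 1,7-diarylheptenyl chain: C1''=C2'' (E-styrene), C3'', C4''H2, C5''H(OH), C6''H2, C7''H2.

The SMILES reads as 2S, 3''S, 5''S. C2 is remote from the other two centres and must be set on its own. C3'' and C5'' are 1,3-related, and ring A and the 5''-hydroxyl lie syn when the chain C2''–C6'' is drawn as a zigzag.

Three features are sensitive: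
- C2 epimerises by retro-oxa-Michael opening of ring C under base.
- The 4-hydroxystyrene protonates to a quinone methide, which the 7-OH or the 5''-OH can trap under acid.
- Four free phenols must be carried or masked.

The hardest bond is C8–C3''. It sits between O7 and O1, it competes with the equally activated C6, and it creates an acyclic stereocentre. The 1,3-syn relation is the opposite of what six-membered oxacycle templates give, because equatorial capture places ring A cis to the C5'' side chain, which is the anti series.

The route exploits one feature of this structure. O5'' lies three atoms from C3'' and on the same side as ring A. C3'' is also the terminus of the allyl system C1''–C2''–C3'', which is conjugated to a 4-oxygenated aryl ring and therefore ionises easily. This invites delivery of C8 of ring A to C3'' from an atom held by O5''.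

## Retrosynthetic reasoning

**18 from 17.** The last cut removes only four phenolic silyl ethers. Nothing else is left for the end, because C2 tolerates no base and the free hydroxystyrene tolerates no acid. Buffered fluoride is the one window both accept.

**17 from 8 and 14 (through 15 and 16).** The bond cut is C8–C3''. It is not treated as an arene C–H plus a cation. It is treated as a boron-to-carbon shift of ring A from a boron atom that O5'' holds.
- The cut splits the molecule into two halves of similar size.
- C8 against C6 is encoded in a C–B bond.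
- O5'' stays unprotected.
- No stereochemistry is needed at C1'' or C3'' of the chain, because all allylic isomers of 14 pass through one cation.
- The forward reaction must ionise the allylic alcohol, keep the cation tied to boron, and transfer ring A to one face of C3''.

**8 from 7.** The C–B bond is traced to a C–I bond. The forward step must give the free boronic acid, because only that exchanges with the hydroxyls of 14.

**7 from 5 and 6.** The bond cut is C2–C1' (ring B). It is preferred over the O1–C2 bond of a chalcone, because catalytic asymmetric conjugate arylation of a chromone has close precedent, whereas oxa-Michael closure of a plain 2'-hydroxychalcone does not. C2 is set on a small, rigid substrate before the halves meet.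

**5 from 3, 2 and 1 (through 4).** Ring C is cut at O1–C2 and C2–C3. The acetyl group of 3 supplies C3 and C4, and a one-carbon amide acetal supplies C2. Iodine is placed first, while C3 of 1 is still flanked by two free hydroxyls and differs most from C5.

**14 from 11 and 13.** The alkene C2''=C3'' is cut by cross-metathesis. The hydroxyl may sit at C1'' and may be racemic, because the key step erases that information.

**11 from 10 from 9, and 13 from 12.** C5'' comes from a catalytic asymmetric allyl transfer to aldehyde 10. Aldehyde 10 is one Heck arylation away from 9. Alcohol 13 is one vinyl addition away from 12.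

## Alternatives that were turned down

**Alternative 1:** the textbook, biomimetic cut of C8–C3'' as arene C–H plus allyl cation. The forward key step is an acid-promoted Friedel–Crafts alkylation of flavanone A1 with diol A2.
- C6 and C8 of A1 are both ortho to the 7-OH and both ortho or para to all three oxygens, so the C6-linked isomer A3 is a real competitor.
- The cation is planar and the nucleophile arrives from outside, so C5'' exerts no useful bias on C3''.
- The same acid lets the 7-OH and the 5''-OH add back to the styrene.
- Up to four isomers would have to be separated at the last stage. The brevity is only apparent.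

**Alternative 2:** C8–C3'' by 1,4-addition to dienone A4, followed by reduction of the C5'' ketone of A5. The forward key step is an asymmetric conjugate arylation, or a phenol Michael addition with hemiketalisation. This is the shortest paper route.
- The C5'' carbonyl of A5 lies between two methylene groups, so no small chiral reductant distinguishes its faces.
- A β-aryl stereocentre gives little 1,3-induction.
- The 7-OH masks the ketone as a hemiketal.
- A ring A boronic acid with two ortho oxygens is lost by protodeboronation in the aqueous base these additions need, and 1,6-addition competes.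
- C5'' would rest on the outcome of enzyme screening.

**Alternative 3:** a three-component Prins cyclisation with Friedel–Crafts capture. Alcohol 11, aldehyde 12 and an unacylated ring A phenol would give tetrahydropyran A6. Opening of its benzylic C–O bond would then give the styrene A7. The step forms O–C1'', C1''–C2'' and C3''–C8 at once and has good precedent.
- Equatorial capture gives the all-cis ring, which is the 3'',5''-anti series A7.
- C3'' would then need inversion.
- Opening a tetrahydropyran to a hydroxy-styrene is thermodynamically uphill.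
- C2 against C4 of the phenol is unsolved.
- The acyl carbon of ring C would have to be added afterwards to an acid-sensitive compound.

Key step: step 10

Assumption: compounds 1, 6, 9 and 12 are taken as catalogue items; locants O1–C8a refer to the chromanone and C1''–C7'' to the heptenyl chain counted from the styrene end.

## Steps

Step 1
Reactants: 1 1-(2,4-dihydroxy-6-methoxyphenyl)ethan-1-one
Product: 2 1-(2,4-dihydroxy-3-iodo-6-methoxyphenyl)ethan-1-one
Conditions: I2 (1.0 equiv), NaHCO3, THF/H2O, 0 °C to rt
Reagents that add atoms: iodine, II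
Why: Electrophilic aromatic iodination of a phenoxide-type nucleophile; under bicarbonate the carbon flanked by two hydroxyls is attacked, as in the conversion of resorcinol into 2-iodoresorcinol, and C5 is flanked by the larger, weaker OMe donor.

Step 2
Reactants: 2 1-(2,4-dihydroxy-3-iodo-6-methoxyphenyl)ethan-1-one
Product: 3 1-[2-hydroxy-3-iodo-6-methoxy-4-(triisopropylsilyloxy)phenyl]ethan-1-one
Conditions: TIPSCl (1.05 equiv), imidazole, DMF, rt
Reagents that add atoms: chlorotriisopropylsilane, CC(C)[Si](Cl)(C(C)C)C(C)C
Why: Selective O-silylation; the 2-OH is hydrogen-bonded to the acetyl group and buried between iodine and the ketone, so only the more acidic 4-OH reacts, and the bulky silyl group is chosen to survive the amide acetal and the mild bases that follow.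

Step 3
Reactants: 3 1-[2-hydroxy-3-iodo-6-methoxy-4-(triisopropylsilyloxy)phenyl]ethan-1-one
Product: 5 8-iodo-5-methoxy-7-(triisopropylsilyloxy)-4H-chromen-4-one, via enaminone 4 (not isolated)
Conditions: DMF-DMA, toluene, 90 °C; evaporate; AcOH, 60 °C
Reagents that add atoms: N,N-dimethylformamide dimethyl acetal, COC(OC)N(C)C
Why: Standard enaminone route to chromones; the acetyl methyl group condenses with the amide acetal, and in acetic acid the 2-OH adds to the enaminone and expels dimethylamine (6-endo addition-elimination) to close ring C.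

Step 4
Reactants: 5 8-iodo-5-methoxy-7-(triisopropylsilyloxy)-4H-chromen-4-one; 6 [4-(tert-butyldimethylsilyloxy)phenyl]boronic acid
Product: 7 (2S)-2-[4-(tert-butyldimethylsilyloxy)phenyl]-8-iodo-5-methoxy-7-(triisopropylsilyloxy)chroman-4-one
Conditions: [RhCl(C2H4)2]2 (1.5 mol %), (1S,4S)-2,5-diphenylbicyclo[2.2.2]octa-2,5-diene (3.3 mol %), KOH (0.1 equiv), toluene/H2O 10:1, 40 °C
Reagents that add atoms: none
Why: Hayashi–Miyaura 1,4-addition of an arylrhodium species to the C2=C3 bond of a chromone, a known entry to flavanones; the C2-symmetric diene shields one face, and the S,S ligand is chosen by analogy with cyclic enones, whose S-type topology maps onto 2S here. The low base loading keeps ring C closed, and the aryl iodide is inert to monovalent rhodium at this temperature.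

Step 5
Reactants: 7 (2S)-2-[4-(tert-butyldimethylsilyloxy)phenyl]-8-iodo-5-methoxy-7-(triisopropylsilyloxy)chroman-4-one
Product: 8 {(2S)-2-[4-(tert-butyldimethylsilyloxy)phenyl]-5-methoxy-4-oxo-7-(triisopropylsilyloxy)chroman-8-yl}boronic acid
Conditions: B2(OH)4 (3 equiv), Pd(OAc)2 (2 mol %), XPhos (4 mol %), KOAc (3 equiv), EtOH, 60 °C
Reagents that add atoms: tetrahydroxydiboron, OB(O)B(O)O
Why: Miyaura-type borylation with tetrahydroxydiboron gives the free boronic acid directly, which is needed because a pinacol ester would not exchange with 14; the bulky biaryl phosphine handles the doubly ortho-substituted iodide, and acetate is too weak a base to open ring C, so C2 is kept.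

Step 6
Reactants: 9 tert-butyl(4-iodophenoxy)dimethylsilane
Product: 10 3-[4-(tert-butyldimethylsilyloxy)phenyl]propanal
Conditions: allyl alcohol (1.5 equiv), Pd(OAc)2 (2 mol %), NaHCO3, Bu4NCl, DMF, 45 °C
Reagents that add atoms: allyl alcohol, C=CCO
Why: Heck arylation of allyl alcohol under ligand-free phase-transfer conditions; aryl adds to the terminal carbon, β-hydride elimination runs towards the carbinol, and the enol tautomerises to the aldehyde.

Step 7
Reactants: 10 3-[4-(tert-butyldimethylsilyloxy)phenyl]propanal
Product: 11 (3S)-1-[4-(tert-butyldimethylsilyloxy)phenyl]hex-5-en-3-ol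
Conditions: allyltributylstannane (1.2 equiv), (R)-BINOL (10 mol %), Ti(OiPr)4 (10 mol %), 4 Å MS, CH2Cl2, −20 °C; aq NaHCO3
Reagents that add atoms: allyltributylstannane, C=CC[Sn](CCCC)(CCCC)CCCC
Why: Keck allylation; the titanium (R)-binaphtholate directs allyl to the Re face of linear aldehydes, which here means 3S (the future 5''S), and unbranched 3-arylpropanals are among the best substrates of this reaction.

Step 8
Reactants: 12 4-(tert-butyldimethylsilyloxy)benzaldehyde
Product: 13 1-[4-(tert-butyldimethylsilyloxy)phenyl]prop-2-en-1-ol (racemic)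
Conditions: vinylmagnesium bromide (1.1 equiv), THF, −78 to 0 °C; H2O
Reagents that add atoms: vinylmagnesium bromide, C=C[Mg]Br
Why: Plain Grignard 1,2-addition; the new carbinol centre is left racemic on purpose because step 10 erases it, and a neutral quench avoids ionisation of the electron-rich benzylic alcohol.

Step 9
Reactants: 11 (3S)-1-[4-(tert-butyldimethylsilyloxy)phenyl]hex-5-en-3-ol; 13 1-[4-(tert-butyldimethylsilyloxy)phenyl]prop-2-en-1-ol (2 equiv)
Product: 14 (2E,5S)-1,7-bis[4-(tert-butyldimethylsilyloxy)phenyl]hept-2-ene-1,5-diol (both C1 epimers)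
Conditions: second-generation Hoveyda–Grubbs catalyst RuCl2(H2IMes)(=CH-C6H4-2-OiPr) (3 mol %), 1,4-benzoquinone (10 mol %), CH2Cl2, 40 °C
Reagents that add atoms: none
Why: Olefin cross-metathesis of a type 1 homoallylic alcohol with a type 2 secondary allylic alcohol, which favours the cross product and the E alkene; free hydroxyls are tolerated, and benzoquinone suppresses ruthenium hydride isomerisation of the allylic alcohol.

Step 10
Reactants: 8 {(2S)-2-[4-(tert-butyldimethylsilyloxy)phenyl]-5-methoxy-4-oxo-7-(triisopropylsilyloxy)chroman-8-yl}boronic acid (1.1 equiv); 14 (2E,5S)-1,7-bis[4-(tert-butyldimethylsilyloxy)phenyl]hept-2-ene-1,5-diol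
Product: 17 (2S)-2-[4-(tert-butyldimethylsilyloxy)phenyl]-8-{(1E,3S,5S)-1,7-bis[4-(tert-butyldimethylsilyloxy)phenyl]-5-hydroxyhept-1-en-3-yl}-5-methoxy-7-(triisopropylsilyloxy)chroman-4-one, via cyclic boronate 15 (not isolated), via borate monoester 16 (not isolated)
Conditions: toluene, 40 °C, evaporate (twice, azeotropic drying); CH2Cl2/HFIP 4:1, (PhO)2P(O)OH (5 mol %), −20 °C to rt; pH 7 buffer
Reagents that add atoms: none
Why: Proposed new method: after esterification of the hydroxyls of 14 by 8, the weak acid in HFIP ionises the allylic C–O bond next to the 4-silyloxyphenyl ring, and internal return of the boron-bound oxygen at C3'' gives the six-membered boronate 15, so that both C1'' epimers, both C3'' epimers and both allylic regioisomers feed one planar C1''–C2''–C3'' cation that stays tied to boron through O5''. Re-ionisation of 15 leaves an oxyanion on boron (completed to a tetrahedral boronate by phosphate or HFIP), and ring A then moves from boron to C3'' by ipso attack of C8 through a six-membered chair made of C8, C3'', C4'', C5'', O5'' and B, which gives 16 and, after hydrolysis, 17. The closest known reaction types are the Petasis reaction, the addition of aryl boronates to oxocarbenium ions and quinone methides, the metal-free dehydrative coupling of allylic and benzhydryl alcohols with boronic acids, and boronic acid-promoted ionisation of allylic alcohols in HFIP; what is new is the use of a neighbouring carbinol as the tether. No ring of the target is closed; the only ring formed is the transient 1,3,2-dioxaborinane of 15, closed by 6-exo capture of the cation. C3'' is controlled by C5'': with the arylethyl chain and the styryl group both equatorial the chair has the topology of an Evans–Saksena reduction, in which the group delivered from boron ends syn to the tethering oxygen, so 5''S gives 3''S, while C2 and C5'' are not touched. Site selectivity on ring A (C8, not C6) is fixed by the position of boron and helped by the three oxygen substituents ortho and para to C8, which stabilise the ipso arenium ion. Attack at C3'' and not at C1'' is secured by a six- against an eight-membered transition state and by keeping the styrene conjugated, and the extended cation gives the E alkene. The step needs aryl transfer to outrun protodeboronation and proton loss from C4'', which is why water is removed first and only a weak acid is used at low temperature.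

Step 11
Reactants: 17 (2S)-2-[4-(tert-butyldimethylsilyloxy)phenyl]-8-{(1E,3S,5S)-1,7-bis[4-(tert-butyldimethylsilyloxy)phenyl]-5-hydroxyhept-1-en-3-yl}-5-methoxy-7-(triisopropylsilyloxy)chroman-4-one
Product: 18 (2S)-7-hydroxy-8-[(1E,3S,5S)-5-hydroxy-1,7-bis(4-hydroxyphenyl)hept-1-en-3-yl]-2-(4-hydroxyphenyl)-5-methoxychroman-4-one
Conditions: TBAF (4.4 equiv), AcOH (4.4 equiv), THF, 0 °C
Reagents that add atoms: none
Why: Fluoride cleavage of four aryl silyl ethers, which are far more labile than alkyl silyl ethers; the acetic acid buffer keeps the phenols protonated, so that neither retro-oxa-Michael opening at C2 nor acid-triggered addition of the 7-OH or 5''-OH to the styrene is expected.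

## Compound list

1 | 1-(2,4-dihydroxy-6-methoxyphenyl)ethan-1-one | CC(=O)c1c(O)cc(O)cc1OC | starting material
2 | 1-(2,4-dihydroxy-3-iodo-6-methoxyphenyl)ethan-1-one | CC(=O)c1c(O)c(I)c(O)cc1OC | intermediate
3 | 1-[2-hydroxy-3-iodo-6-methoxy-4-(triisopropylsilyloxy)phenyl]ethan-1-one | CC(=O)c1c(O)c(I)c(O[Si](C(C)C)(C(C)C)C(C)C)cc1OC | intermediate
4 | (E)-3-(dimethylamino)-1-[2-hydroxy-3-iodo-6-methoxy-4-(triisopropylsilyloxy)phenyl]prop-2-en-1-one | CN(C)/C=C/C(=O)c1c(O)c(I)c(O[Si](C(C)C)(C(C)C)C(C)C)cc1OC | intermediate
5 | 8-iodo-5-methoxy-7-(triisopropylsilyloxy)-4H-chromen-4-one | COc1cc(O[Si](C(C)C)(C(C)C)C(C)C)c(I)c2occc(=O)c12 | intermediate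
6 | [4-(tert-butyldimethylsilyloxy)phenyl]boronic acid | CC(C)(C)[Si](C)(C)Oc1ccc(B(O)O)cc1 | starting material
7 | (2S)-2-[4-(tert-butyldimethylsilyloxy)phenyl]-8-iodo-5-methoxy-7-(triisopropylsilyloxy)chroman-4-one | COc1cc(O[Si](C(C)C)(C(C)C)C(C)C)c(I)c2c1C(=O)C[C@@H](c1ccc(O[Si](C)(C)C(C)(C)C)cc1)O2 | intermediate
8 | {(2S)-2-[4-(tert-butyldimethylsilyloxy)phenyl]-5-methoxy-4-oxo-7-(triisopropylsilyloxy)chroman-8-yl}boronic acid | COc1cc(O[Si](C(C)C)(C(C)C)C(C)C)c(B(O)O)c2c1C(=O)C[C@@H](c1ccc(O[Si](C)(C)C(C)(C)C)cc1)O2 | intermediate
9 | tert-butyl(4-iodophenoxy)dimethylsilane | CC(C)(C)[Si](C)(C)Oc1ccc(I)cc1 | starting material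
10 | 3-[4-(tert-butyldimethylsilyloxy)phenyl]propanal | CC(C)(C)[Si](C)(C)Oc1ccc(CCC=O)cc1 | intermediate
11 | (3S)-1-[4-(tert-butyldimethylsilyloxy)phenyl]hex-5-en-3-ol | C=CC[C@@H](O)CCc1ccc(O[Si](C)(C)C(C)(C)C)cc1 | intermediate
12 | 4-(tert-butyldimethylsilyloxy)benzaldehyde | CC(C)(C)[Si](C)(C)Oc1ccc(C=O)cc1 | starting material
13 | 1-[4-(tert-butyldimethylsilyloxy)phenyl]prop-2-en-1-ol (racemic) | C=CC(O)c1ccc(O[Si](C)(C)C(C)(C)C)cc1 | intermediate
14 | (2E,5S)-1,7-bis[4-(tert-butyldimethylsilyloxy)phenyl]hept-2-ene-1,5-diol (both C1 epimers) | OC(/C=C/C[C@@H](O)CCc1ccc(O[Si](C)(C)C(C)(C)C)cc1)c1ccc(O[Si](C)(C)C(C)(C)C)cc1 | intermediate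
15 | (6S)-2-(flavanon-8-yl)-4-[(E)-4-silyloxystyryl]-6-[2-(4-silyloxyphenyl)ethyl]-1,3,2-dioxaborinane (both C4 epimers) | COc1cc(O[Si](C(C)C)(C(C)C)C(C)C)c(B2OC(/C=C/c3ccc(O[Si](C)(C)C(C)(C)C)cc3)C[C@H](CCc3ccc(O[Si](C)(C)C(C)(C)C)cc3)O2)c2c1C(=O)C[C@@H](c1ccc(O[Si](C)(C)C(C)(C)C)cc1)O2 | intermediate
16 | 5''-O-dihydroxyboryl ester of 17 | COc1cc(O[Si](C(C)C)(C(C)C)C(C)C)c([C@H](/C=C/c2ccc(O[Si](C)(C)C(C)(C)C)cc2)C[C@@H](OB(O)O)CCc2ccc(O[Si](C)(C)C(C)(C)C)cc2)c2c1C(=O)C[C@@H](c1ccc(O[Si](C)(C)C(C)(C)C)cc1)O2 | intermediate
17 | (2S)-2-[4-(tert-butyldimethylsilyloxy)phenyl]-8-{(1E,3S,5S)-1,7-bis[4-(tert-butyldimethylsilyloxy)phenyl]-5-hydroxyhept-1-en-3-yl}-5-methoxy-7-(triisopropylsilyloxy)chroman-4-one | COc1cc(O[Si](C(C)C)(C(C)C)C(C)C)c([C@H](/C=C/c2ccc(O[Si](C)(C)C(C)(C)C)cc2)C[C@@H](O)CCc2ccc(O[Si](C)(C)C(C)(C)C)cc2)c2c1C(=O)C[C@@H](c1ccc(O[Si](C)(C)C(C)(C)C)cc1)O2 | intermediate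
18 | (2S)-7-hydroxy-8-[(1E,3S,5S)-5-hydroxy-1,7-bis(4-hydroxyphenyl)hept-1-en-3-yl]-2-(4-hydroxyphenyl)-5-methoxychroman-4-one | COc1cc(O)c([C@H](/C=C/c2ccc(O)cc2)C[C@@H](O)CCc2ccc(O)cc2)c2c1C(=O)C[C@@H](c1ccc(O)cc1)O2 | target

## Step count and least certain steps

Total step count: 11. Longest linear sequence: 7 steps (steps 1–5, 10, 11).

**Step 10 (key step, proposed new method).** Three things are most likely to go wrong:
- Protodeboronation of the doubly ortho-oxygenated boronic acid may be faster than aryl transfer. Untethered attack through C6–H would then follow.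
- The cation may lose a proton from C4''.
- Facial selectivity may be poor if a boat competes with the chair, because the ipso carbon is crowded by the 7-silyloxy group.

The fallback replaces the tethered transfer by a stereospecific Suzuki–Miyaura-type allyl–aryl coupling, which is known to run with inversion on (E)-1-aryl-3-alkylallyl carbonates. It sets out from 11 and uses 8 unchanged. Silylation of 11 (TBSOTf, 2,6-lutidine) gives the bis-silyl ether F1, and ozonolysis gives the β-silyloxy aldehyde F2. A catalytic asymmetric alkenylzinc addition follows: tert-butyl(4-ethynylphenoxy)dimethylsilane, Cy2BH, then Et2Zn, with the morpholinoisoborneol antipode that gives the 3R carbinol. This gives the anti-configured allylic alcohol F3, and methyl chloroformate gives the carbonate F4. Zerovalent palladium (Pd2(dba)3, PPh3, THF, 40 °C) ionises F4 with inversion. Ring A of 8 is then transferred from palladium with retention, at the carbon that keeps the styrene conjugated, which gives the pentasilyl ether F5 with 3''S. HF·pyridine in THF removes all five silyl groups, and the route comes back at 18.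

**Step 5.** Two processes are the likely failures. Oxidative addition at the iodide flanked by O1 and the silyloxy group may be slow. The phenolic silyl ethers and the new C–B bond may be lost in warm ethanol. The fallback sets out from 7. It uses an aprotic Miyaura borylation (PdCl2(dppf), B2pin2, KOAc, dioxane, 80 °C) to give the isolable pinacol boronate F6. This is unmasked separately by oxidative cleavage of the pinacol (NaIO4, NH4OAc, acetone/H2O, rt), and the route comes back at 8.

**Step 1.** The likely failure is competing iodination at C5, or twofold iodination, because both free positions are ortho or para to all three oxygens. The fallback moves the halogenation to the bicyclic stage. There, bond fixation in the benzopyranone and the 5-OMe group next to C6 favour C8. It sets out from 1. Silylation gives the 4-O-silyl acetophenone F7. The amide acetal sequence of step 3 gives the chromone F8. Iodination with I2 and AgO2CCF3 in CH2Cl2 comes back at 5.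

**Step 9.** The likely failures are redox isomerisation of the aryl allyl alcohol to the ketone by ruthenium hydrides, and sluggish turnover of the hindered type 2 partner, which would leave self-metathesis of 11 as the main event. The fallback sets out from 11. Cross-metathesis with crotonaldehyde, a well-behaved electron-poor partner, gives the δ-hydroxy enal F9. 1,2-Addition of 4-(tert-butyldimethylsilyloxy)phenylmagnesium bromide (2.2 equiv, THF, −78 °C) comes back at 14.

## Further compounds

F1 | step 10 | (3S)-3-(tert-butyldimethylsilyloxy)-1-[4-(tert-butyldimethylsilyloxy)phenyl]hex-5-ene | C=CC[C@@H](O[Si](C)(C)C(C)(C)C)CCc1ccc(O[Si](C)(C)C(C)(C)C)cc1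
F2 | step 10 | (3S)-3-(tert-butyldimethylsilyloxy)-5-[4-(tert-butyldimethylsilyloxy)phenyl]pentanal | O=CC[C@@H](O[Si](C)(C)C(C)(C)C)CCc1ccc(O[Si](C)(C)C(C)(C)C)cc1
F3 | step 10 | (1E,3R,5S)-5-(tert-butyldimethylsilyloxy)-1,7-bis[4-(tert-butyldimethylsilyloxy)phenyl]hept-1-en-3-ol | O[C@@H](/C=C/c1ccc(O[Si](C)(C)C(C)(C)C)cc1)C[C@@H](O[Si](C)(C)C(C)(C)C)CCc1ccc(O[Si](C)(C)C(C)(C)C)cc1
F4 | step 10 | methyl carbonate of F3 | COC(=O)O[C@@H](/C=C/c1ccc(O[Si](C)(C)C(C)(C)C)cc1)C[C@@H](O[Si](C)(C)C(C)(C)C)CCc1ccc(O[Si](C)(C)C(C)(C)C)cc1
F5 | step 10 | 5''-O-tert-butyldimethylsilyl ether of 17 | COc1cc(O[Si](C(C)C)(C(C)C)C(C)C)c([C@H](/C=C/c2ccc(O[Si](C)(C)C(C)(C)C)cc2)C[C@@H](O[Si](C)(C)C(C)(C)C)CCc2ccc(O[Si](C)(C)C(C)(C)C)cc2)c2c1C(=O)C[C@@H](c1ccc(O[Si](C)(C)C(C)(C)C)cc1)O2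
F6 | step 5 | pinacol ester of 8 | COc1cc(O[Si](C(C)C)(C(C)C)C(C)C)c(B3OC(C)(C)C(C)(C)O3)c2c1C(=O)C[C@@H](c1ccc(O[Si](C)(C)C(C)(C)C)cc1)O2
F7 | step 1 | 1-[2-hydroxy-6-methoxy-4-(triisopropylsilyloxy)phenyl]ethan-1-one | CC(=O)c1c(O)cc(O[Si](C(C)C)(C(C)C)C(C)C)cc1OC
F8 | step 1 | 5-methoxy-7-(triisopropylsilyloxy)-4H-chromen-4-one | COc1cc(O[Si](C(C)C)(C(C)C)C(C)C)cc2occc(=O)c12
F9 | step 9 | (2E,5S)-7-[4-(tert-butyldimethylsilyloxy)phenyl]-5-hydroxyhept-2-enal | O=C/C=C/C[C@@H](O)CCc1ccc(O[Si](C)(C)C(C)(C)C)cc1
A1 | alternative 1 | (2S)-7-hydroxy-2-(4-hydroxyphenyl)-5-methoxychroman-4-one | COc1cc(O)cc2c1C(=O)C[C@@H](c1ccc(O)cc1)O2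
A2 | alternative 1 | (1E,5S)-1,7-bis(4-hydroxyphenyl)hept-1-ene-3,5-diol (C3 epimers) | OC(/C=C/c1ccc(O)cc1)C[C@@H](O)CCc1ccc(O)cc1
A3 | alternative 1 | C6-linked regioisomer of 18 (C3'' epimers) | COc1c(C(/C=C/c2ccc(O)cc2)C[C@@H](O)CCc2ccc(O)cc2)c(O)cc2c1C(=O)C[C@@H](c1ccc(O)cc1)O2
A4 | alternative 2 | (4E,6E)-1,7-bis(4-hydroxyphenyl)hepta-4,6-dien-3-one | O=C(CCc1ccc(O)cc1)/C=C/C=C/c1ccc(O)cc1
A5 | alternative 2 | 5''-ketone corresponding to 18 | COc1cc(O)c([C@H](/C=C/c2ccc(O)cc2)CC(=O)CCc2ccc(O)cc2)c2c1C(=O)C[C@@H](c1ccc(O)cc1)O2
A6 | alternative 3 | all-cis 4-(2,6-dihydroxy-4-methoxyphenyl)-2-(4-hydroxyphenyl)-6-[2-(4-hydroxyphenyl)ethyl]tetrahydropyran | COc1cc(O)c(c(O)c1)[C@@H]1C[C@H](CCc2ccc(O)cc2)O[C@H](c2ccc(O)cc2)C1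
A7 | alternative 3 | 2-[(1E,3R,5S)-5-hydroxy-1,7-bis(4-hydroxyphenyl)hept-1-en-3-yl]-5-methoxybenzene-1,3-diol | COc1cc(O)c(c(O)c1)[C@@H](/C=C/c1ccc(O)cc1)C[C@@H](O)CCc1ccc(O)cc1
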